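The plan rests on cutting C5–C10 and C8–C9 of the decalin, the two bonds that an intramolecular Diels–Alder reaction of a deca-1,7,9-triene forms. The feature exploited is this: C5, C10, C9 and C8 are four contiguous stereocentres of ring B, ring A is closed by the tether C1–C4, and C8 bears exactly the methyl group and oxygen of a 1-methyl-1-silyloxy diene terminus. One copper-bis(oxazoline)-catalysed cycloaddition thus closes rings A and B and sets all four ring stereocentres. The precursor is an acyclic N-enoyl oxazolidinone with an E-configured C9=C10 dienophile and an (E,Z)-silyloxy diene C5–C8. C13 comes from a desymmetrised anhydride and is joined at C11 by Wittig olefination.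

Key step: step 12

Numbering: labdane numbering (C1–C20) is used for all compounds. Compounds 1, 3–5, 7, 10–12 and 14–16 are racemic at the carbinol carbon C8, which becomes sp2 in step 10.

Assumption: quinidine is taken to open 22 to the 3S half-ester, by analogy with the quinine-mediated opening of other 3-alkylglutaric anhydrides to the 3R series. If the sense proves opposite, quinine takes its place.

Step 1
Reactants: 1 butane-1,3-diol (racemic); 2 1-phenyl-1H-tetrazole-5-thiol
Product: 3 4-[(1-phenyl-1H-tetrazol-5-yl)sulfanyl]butan-2-ol (racemic)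
Conditions: PPh3, DIAD, THF, 0 °C → rt
Reagents that add atoms: none
Why: Mitsunobu thioetherification, in which the acidic thiol displaces the activated primary hydroxyl much faster than the secondary one, so one equivalent of reagents should leave the C8 carbinol free.

Step 2
Reactants: 3 4-[(1-phenyl-1H-tetrazol-5-yl)sulfanyl]butan-2-ol
Product: 4 5-{[3-(tert-butyldimethylsilyloxy)butyl]sulfanyl}-1-phenyl-1H-tetrazole
Conditions: TBSCl, imidazole, CH2Cl2, rt
Reagents that add atoms: tert-butyldimethylsilyl chloride, CC(C)(C)[Si](C)(C)Cl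
Why: Imidazole-promoted silylation of a secondary alcohol masks the future C8 oxygen against the bases and the borane used later.

Step 3
Reactants: 4 5-{[3-(tert-butyldimethylsilyloxy)butyl]sulfanyl}-1-phenyl-1H-tetrazole
Product: 5 5-{[3-(tert-butyldimethylsilyloxy)butyl]sulfonyl}-1-phenyl-1H-tetrazole
Conditions: 30% H2O2, (NH4)6Mo7O24·4H2O (cat.), EtOH, 0 °C → rt
Reagents that add atoms: hydrogen peroxide, OO
Why: Molybdate-catalysed peroxide oxidation takes the sulfide to the sulfone and leaves a secondary TBS ether untouched.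

Step 4
Reactants: 5 5-{[3-(tert-butyldimethylsilyloxy)butyl]sulfonyl}-1-phenyl-1H-tetrazole; 6 2,2-dimethylpent-4-enal
Product: 7 tert-butyl{[(4E)-6,6-dimethylnona-4,8-dien-2-yl]oxy}dimethylsilane
Conditions: KN(SiMe3)2 added to 5 + 6, DME, −60 °C → rt; aq. NH4Cl
Reagents that add atoms: none
Why: Julia–Kocienski olefination of a non-enolisable α-quaternary aldehyde (addition, Smiles rearrangement, anti elimination) should give the E C5=C6 alkene, helped by the potassium counter-ion, the polar solvent and the bulk at C4.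

Step 5
Reactants: 8 ethyl acetoacetate
Product: 9 ethyl (2E)-3-{[(trifluoromethyl)sulfonyl]oxy}but-2-enoate
Conditions: Tf2O, aq. Me4NOH, hexane, 5 °C
Reagents that add atoms: triflic anhydride, O=S(=O)(OS(=O)(=O)C(F)(F)F)C(F)(F)F
Why: O-Triflation under Schotten–Baumann conditions traps the non-chelated ammonium enolate, which should place the triflate trans to the ester (E enol triflate).

Step 6
Reactants: 7 tert-butyl{[(4E)-6,6-dimethylnona-4,8-dien-2-yl]oxy}dimethylsilane; 9 ethyl (2E)-3-{[(trifluoromethyl)sulfonyl]oxy}but-2-enoate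
Product: 11 ethyl (2E,8E)-11-(tert-butyldimethylsilyloxy)-3,7,7-trimethyldodeca-2,8-dienoate, via B-alkyl-9-BBN borane 10 (not isolated)
Conditions: 9-BBN-H, THF, 0 °C → rt; then 9, PdCl2(dppf) (5 mol %), AsPh3, Cs2CO3, DMF–H2O, rt
Reagents that add atoms: 9-borabicyclo[3.3.1]nonane, B1C2CCCC1CCC2 (its boron framework appears in 10 only)
Why: Hydroboration followed by B-alkyl Suzuki–Miyaura coupling, in which 9-BBN-H selects the monosubstituted alkene over the hindered internal one and the coupling keeps the triflate geometry, fixes E C9=C10 (C20 cis to C11) without an isomer separation.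

Step 7
Reactants: 11 ethyl (2E,8E)-11-(tert-butyldimethylsilyloxy)-3,7,7-trimethyldodeca-2,8-dienoate
Product: 12 (2E,8E)-11-(tert-butyldimethylsilyloxy)-3,7,7-trimethyldodeca-2,8-dienoic acid
Conditions: LiOH, THF–MeOH–H2O, 50 °C; then 1 M HCl to pH 3, 0 °C
Reagents that add atoms: lithium hydroxide, [Li+].[OH-]
Why: Ester saponification, in which hydroxide touches neither the TBS ether nor either alkene geometry.

Step 8
Reactants: 12 (2E,8E)-11-(tert-butyldimethylsilyloxy)-3,7,7-trimethyldodeca-2,8-dienoic acid; 13 oxazolidin-2-one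
Product: 15 3-[(2E,8E)-11-(tert-butyldimethylsilyloxy)-3,7,7-trimethyldodeca-2,8-dienoyl]oxazolidin-2-one, via mixed pivalic anhydride 14 (not isolated)
Conditions: PivCl, Et3N, THF, −20 °C; then LiCl, 13, −20 °C → rt
Reagents that add atoms: pivaloyl chloride, CC(C)(C)C(=O)Cl (its atoms appear in 14 only)
Why: LiCl-assisted N-acylation through a mixed anhydride, in which the oxazolidinone attacks the enoyl carbonyl because the pivaloyl carbonyl is shielded, and the low temperature suppresses deconjugation.

Step 9
Reactants: 15 3-[(2E,8E)-11-(tert-butyldimethylsilyloxy)-3,7,7-trimethyldodeca-2,8-dienoyl]oxazolidin-2-one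
Product: 16 3-[(2E,8E)-11-hydroxy-3,7,7-trimethyldodeca-2,8-dienoyl]oxazolidin-2-one
Conditions: 48% aq. HF, MeCN, 0 °C → rt
Reagents that add atoms: none
Why: Acidic fluoride desilylation is chosen because basic fluoride would endanger the imide.

Step 10
Reactants: 16 3-[(2E,8E)-11-hydroxy-3,7,7-trimethyldodeca-2,8-dienoyl]oxazolidin-2-one
Product: 17 3-[(2E,8E)-3,7,7-trimethyl-11-oxododeca-2,8-dienoyl]oxazolidin-2-one
Conditions: Dess–Martin periodinane, NaHCO3, CH2Cl2, 0 °C
Reagents that add atoms: none
Why: Buffered Dess–Martin oxidation is neutral enough to give the β,γ-unsaturated ketone without drift of C5=C6 into conjugation, which is why C8 is carried as a carbinol and not as an acid-labile ketal.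

Step 11
Reactants: 17 3-[(2E,8E)-3,7,7-trimethyl-11-oxododeca-2,8-dienoyl]oxazolidin-2-one
Product: 18 3-[(2E,8E,10Z)-11-(tert-butyldimethylsilyloxy)-3,7,7-trimethyldodeca-2,8,10-trienoyl]oxazolidin-2-one
Conditions: TBSOTf, Et3N, CH2Cl2, −78 → 0 °C; filtration through Et3N-deactivated silica
Reagents that add atoms: tert-butyldimethylsilyl triflate, CC(C)(C)[Si](C)(C)OS(=O)(=O)C(F)(F)F
Why: Soft enolisation (silyl triflate and amine) removes a doubly activated C7 proton rather than one of C17, giving the conjugated dienol ether, and allylic strain between C17 and C6 should favour the Z C7=C8 geometry with oxygen cis to C6.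

Step 12
Reactants: 18 3-[(2E,8E,10Z)-11-(tert-butyldimethylsilyloxy)-3,7,7-trimethyldodeca-2,8,10-trienoyl]oxazolidin-2-one
Product: 19 3-[(5S,8R,9R,10S)-8α-(tert-butyldimethylsilyloxy)drim-6-en-11-oyl]oxazolidin-2-one (5α-H, 9α-H, 10β-CH3, 8β-CH3)
Conditions: [Cu((R,R)-tBu-box)](SbF6)2 (20 mol %, from CuCl2, AgSbF6 and 2,2′-isopropylidenebis[(4R)-4-tert-butyl-2-oxazoline]), 4 Å molecular sieves, CH2Cl2, −20 °C → rt
Reagents that add atoms: none
Why: Proposed new method: two-point binding of both imide carbonyls to the square-planar divalent copper centre lowers the LUMO of C9=C10, and the donor-substituted diene, whose largest HOMO coefficient sits on C5, bonds C5 to the β-carbon C10 slightly ahead of C8 to C9 in an asynchronous [4+2] cycloaddition (at the stepwise limit, a vinylogous Mukaiyama–Michael addition followed by aldol closure of the copper enolate on the silyloxocarbenium ion makes the same bonds). The closest known reactions are the bis(oxazoline)copper-catalysed intramolecular Diels–Alder cyclisations of (E,E,E)-deca-2,8,10-trienoyl oxazolidinones to trans-decalins and the Mukaiyama–Michael additions of silyl enol ethers to such chelated acceptors; new here are the β,β-disubstituted dienophile and the fully substituted diene terminus. Ring B closes as the six-membered cyclohexene of the cycloaddition and ring A as a six-membered carbocycle through the chair-folded tether C1–C4 (6-exo-trig for each ring if the bonds form one after the other). C9 and C10 follow from suprafacial addition to the E dienophile (C20 and C11 cis), C5 and C8 from the diene geometry (C4 and C17 outside and hence cis, H5 and the silyloxy group inside), the trans fusion from the carbonyl-endo transition state, and the absolute sense from the ligand, because in the s-cis chelate the tert-butyl group of the (R,R)-ligand covers the Re face of C9 and bonding occurs on the Si face, whereas the (S,S)-ligand would lead to the antipode. The step needs endo and facial selectivity and survival of the silyl enol ether: the C20 methyl locks the s-cis acyl conformer, the C4 gem-dimethyl group favours the folded chain (Thorpe–Ingold effect), the bulky TBS group resists silyl transfer, and the sieves exclude the water that would protodesilylate the diene.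

Step 13
Reactants: 19 3-[(5S,8R,9R,10S)-8α-(tert-butyldimethylsilyloxy)drim-6-en-11-oyl]oxazolidin-2-one
Product: 20 S-ethyl (5S,8R,9R,10S)-8α-(tert-butyldimethylsilyloxy)drim-6-ene-11-thioate
Conditions: EtSH, n-BuLi, THF, 0 °C; aq. NH4Cl
Reagents that add atoms: ethanethiol, CCS
Why: Thiolysis (transacylation) of the imide should release even this hindered acyl group, because thiolate attack at the ring carbonyl is reversible while exocyclic cleavage expels the oxazolidinone anion, and the weakly basic thiolate spares C9–H and the β-silyloxy group.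

Step 14
Reactants: 20 S-ethyl (5S,8R,9R,10S)-8α-(tert-butyldimethylsilyloxy)drim-6-ene-11-thioate
Product: 21 (5S,8R,9R,10S)-8α-(tert-butyldimethylsilyloxy)drim-6-en-11-al
Conditions: iBu2AlH, CH2Cl2, −78 °C; aq. potassium sodium tartrate
Reagents that add atoms: none
Why: Partial reduction of a thioester works because the aluminium hemithioacetal persists at −78 °C and collapses to the aldehyde only on work-up, and C9 already holds the more stable equatorial formyl group.

Step 15
Reactants: 22 3-methylglutaric anhydride; 23 benzyl alcohol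
Product: 24 (3S)-5-(benzyloxy)-3-methyl-5-oxopentanoic acid
Conditions: quinidine (1.1 equiv), toluene, −55 °C; 1 M HCl wash; recrystallisation of the 1-phenylethylammonium salt (amine enantiomer chosen to crystallise the 3S half-ester), then 1 M HCl
Reagents that add atoms: none
Why: Alkaloid-mediated desymmetrising alcoholysis of a prochiral anhydride sets C13, the chiral base directing the alcohol to one enantiotopic carbonyl, and crystallisation of the amine salt should raise the enantiopurity.

Step 16
Reactants: 24 (3S)-5-(benzyloxy)-3-methyl-5-oxopentanoic acid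
Product: 25 benzyl (3R)-4-iodo-3-methylbutanoate
Conditions: PhI(OAc)2, I2, 1,2-dichloroethane, hν (tungsten lamp), reflux
Reagents that add atoms: iodine, II
Why: Hunsdiecker-type decarboxylative iodination through the acyl hypoiodite removes the one carbon by which the six-carbon anhydride exceeds the five-carbon unit C12–C16 and turns the acid-bearing CH2 into C12–I, while C13 is never a radical centre (the descriptor changes by priority only).

Step 17
Reactants: 25 benzyl (3R)-4-iodo-3-methylbutanoate
Product: 26 [(2R)-4-(benzyloxy)-2-methyl-4-oxobutyl]triphenylphosphonium iodide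
Conditions: PPh3, MeCN, reflux
Reagents that add atoms: triphenylphosphine, c1ccc(cc1)P(c1ccccc1)c1ccccc1
Why: SN2 quaternisation of the phosphine by a primary iodide, run concentrated so that it outpaces lactonisation of the γ-iodo ester.

Step 18
Reactants: 21 (5S,8R,9R,10S)-8α-(tert-butyldimethylsilyloxy)drim-6-en-11-al; 26 [(2R)-4-(benzyloxy)-2-methyl-4-oxobutyl]triphenylphosphonium iodide
Product: 28 benzyl (11Z,13R)-8α-(tert-butyldimethylsilyloxy)labda-6,11-dien-15-oate, via phosphorus ylide 27 (not isolated)
Conditions: NaN(SiMe3)2, THF, −78 → 0 °C; then 21, −78 °C → rt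
Reagents that add atoms: none
Why: Wittig olefination with a non-stabilised ylide, the most reactive olefination partner for a flanked aldehyde, forms C11=C12 (its geometry is of no consequence), while C13 lies β to phosphorus and cannot epimerise and the shielded axial C9–H resists enolisation.

Step 19
Reactants: 28 benzyl (11Z,13R)-8α-(tert-butyldimethylsilyloxy)labda-6,11-dien-15-oate
Product: 30 (13S)-8α-(tert-butyldimethylsilyloxy)labdan-15-oic acid, via saturated benzyl ester 29 (not isolated)
Conditions: H2 (4 atm), Pt/C, EtOAc, rt; then Pd/C added, H2 (1 atm), rt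
Reagents that add atoms: none
Why: Catalytic hydrogenation on platinum saturates C6=C7 and C11=C12 (no new stereocentre) with little double-bond migration, so the allylic centres C5, C9 and C13 are not scrambled, and palladium then hydrogenolyses the benzyl ester in the same vessel.

Step 20
Reactants: 30 (13S)-8α-(tert-butyldimethylsilyloxy)labdan-15-oic acid
Product: 31 (13S)-8α-hydroxylabdan-15-oic acid
Conditions: Bu4NF (excess), THF, 60 °C; then cold dilute HCl
Reagents that add atoms: none
Why: Fluoride cleavage of the tertiary silyl ether can be driven by heat because nothing base-sensitive remains, and the C8–O bond is not broken.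

Step 21
Reactants: 31 (13S)-8α-hydroxylabdan-15-oic acid
Product: 32 (5S,8R,9R,10S,13S)-8α-formyloxylabdan-15-oic acid (target)
Conditions: HCO2Ac (freshly prepared, excess), pyridine, CH2Cl2, 0 °C → rt; water
Reagents that add atoms: acetic formic anhydride, CC(=O)OC=O
Why: O-Formylation with a mixed anhydride delivers the small formyl group even to a tertiary carbinol with retention at C8, and any mixed anhydride formed at C15 is hydrolysed back to the acid in the neutral aqueous work-up.

Compound list
1 | butane-1,3-diol (racemic) | CC(O)CCO | starting material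
2 | 1-phenyl-1H-tetrazole-5-thiol | Sc1nnnn1-c1ccccc1 | starting material
3 | 4-[(1-phenyl-1H-tetrazol-5-yl)sulfanyl]butan-2-ol (racemic) | CC(O)CCSc1nnnn1-c1ccccc1 | intermediate
4 | 5-{[3-(tert-butyldimethylsilyloxy)butyl]sulfanyl}-1-phenyl-1H-tetrazole (racemic) | CC(CCSc1nnnn1-c1ccccc1)O[Si](C)(C)C(C)(C)C | intermediate
5 | 5-{[3-(tert-butyldimethylsilyloxy)butyl]sulfonyl}-1-phenyl-1H-tetrazole (racemic) | CC(CCS(=O)(=O)c1nnnn1-c1ccccc1)O[Si](C)(C)C(C)(C)C | intermediate
6 | 2,2-dimethylpent-4-enal | C=CCC(C)(C)C=O | starting material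
7 | tert-butyl{[(4E)-6,6-dimethylnona-4,8-dien-2-yl]oxy}dimethylsilane (racemic) | CC(C/C=C/C(C)(C)CC=C)O[Si](C)(C)C(C)(C)C | intermediate
8 | ethyl acetoacetate | CCOC(=O)CC(C)=O | starting material
9 | ethyl (2E)-3-{[(trifluoromethyl)sulfonyl]oxy}but-2-enoate | CCOC(=O)/C=C(\C)OS(=O)(=O)C(F)(F)F | intermediate
10 | 9-[(5E)-8-(tert-butyldimethylsilyloxy)-4,4-dimethylnon-5-en-1-yl]-9-borabicyclo[3.3.1]nonane | CC(C/C=C/C(C)(C)CCCB1C2CCCC1CCC2)O[Si](C)(C)C(C)(C)C | intermediate
11 | ethyl (2E,8E)-11-(tert-butyldimethylsilyloxy)-3,7,7-trimethyldodeca-2,8-dienoate | CCOC(=O)/C=C(\C)CCCC(C)(C)/C=C/CC(C)O[Si](C)(C)C(C)(C)C | intermediate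
12 | (2E,8E)-11-(tert-butyldimethylsilyloxy)-3,7,7-trimethyldodeca-2,8-dienoic acid | OC(=O)/C=C(\C)CCCC(C)(C)/C=C/CC(C)O[Si](C)(C)C(C)(C)C | intermediate
13 | oxazolidin-2-one | O=C1NCCO1 | starting material
14 | (2E,8E)-11-(tert-butyldimethylsilyloxy)-3,7,7-trimethyldodeca-2,8-dienoic pivalic anhydride | CC(C)(C)C(=O)OC(=O)/C=C(\C)CCCC(C)(C)/C=C/CC(C)O[Si](C)(C)C(C)(C)C | intermediate
15 | 3-[(2E,8E)-11-(tert-butyldimethylsilyloxy)-3,7,7-trimethyldodeca-2,8-dienoyl]oxazolidin-2-one | O=C1OCCN1C(=O)/C=C(\C)CCCC(C)(C)/C=C/CC(C)O[Si](C)(C)C(C)(C)C | intermediate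
16 | 3-[(2E,8E)-11-hydroxy-3,7,7-trimethyldodeca-2,8-dienoyl]oxazolidin-2-one | O=C1OCCN1C(=O)/C=C(\C)CCCC(C)(C)/C=C/CC(C)O | intermediate
17 | 3-[(2E,8E)-3,7,7-trimethyl-11-oxododeca-2,8-dienoyl]oxazolidin-2-one | O=C1OCCN1C(=O)/C=C(\C)CCCC(C)(C)/C=C/CC(C)=O | intermediate
18 | 3-[(2E,8E,10Z)-11-(tert-butyldimethylsilyloxy)-3,7,7-trimethyldodeca-2,8,10-trienoyl]oxazolidin-2-one | O=C1OCCN1C(=O)/C=C(\C)CCCC(C)(C)/C=C/C=C(/C)O[Si](C)(C)C(C)(C)C | intermediate
19 | 3-[(5S,8R,9R,10S)-8α-(tert-butyldimethylsilyloxy)drim-6-en-11-oyl]oxazolidin-2-one | O=C1OCCN1C(=O)[C@@H]2[C@@]3(C)CCCC(C)(C)[C@@H]3C=C[C@@]2(C)O[Si](C)(C)C(C)(C)C | intermediate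
20 | S-ethyl (5S,8R,9R,10S)-8α-(tert-butyldimethylsilyloxy)drim-6-ene-11-thioate | CCSC(=O)[C@@H]1[C@@]2(C)CCCC(C)(C)[C@@H]2C=C[C@@]1(C)O[Si](C)(C)C(C)(C)C | intermediate
21 | (5S,8R,9R,10S)-8α-(tert-butyldimethylsilyloxy)drim-6-en-11-al | O=C[C@@H]1[C@@]2(C)CCCC(C)(C)[C@@H]2C=C[C@@]1(C)O[Si](C)(C)C(C)(C)C | intermediate
22 | 3-methylglutaric anhydride | CC1CC(=O)OC(=O)C1 | starting material
23 | benzyl alcohol | OCc1ccccc1 | starting material
24 | (3S)-5-(benzyloxy)-3-methyl-5-oxopentanoic acid | C[C@@H](CC(=O)O)CC(=O)OCc1ccccc1 | intermediate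
25 | benzyl (3R)-4-iodo-3-methylbutanoate | C[C@@H](CI)CC(=O)OCc1ccccc1 | intermediate
26 | [(2R)-4-(benzyloxy)-2-methyl-4-oxobutyl]triphenylphosphonium iodide | C[C@@H](C[P+](c1ccccc1)(c1ccccc1)c1ccccc1)CC(=O)OCc1ccccc1.[I-] | intermediate
27 | benzyl (3R)-3-methyl-4-(triphenylphosphoranylidene)butanoate | C[C@@H](C=P(c1ccccc1)(c1ccccc1)c1ccccc1)CC(=O)OCc1ccccc1 | intermediate
28 | benzyl (11Z,13R)-8α-(tert-butyldimethylsilyloxy)labda-6,11-dien-15-oate | C[C@@H](/C=C\[C@@H]1[C@@]2(C)CCCC(C)(C)[C@@H]2C=C[C@@]1(C)O[Si](C)(C)C(C)(C)C)CC(=O)OCc1ccccc1 | intermediate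
29 | benzyl (13S)-8α-(tert-butyldimethylsilyloxy)labdan-15-oate | C[C@@H](CC[C@@H]1[C@@]2(C)CCCC(C)(C)[C@@H]2CC[C@@]1(C)O[Si](C)(C)C(C)(C)C)CC(=O)OCc1ccccc1 | intermediate
30 | (13S)-8α-(tert-butyldimethylsilyloxy)labdan-15-oic acid | C[C@@H](CC[C@@H]1[C@@]2(C)CCCC(C)(C)[C@@H]2CC[C@@]1(C)O[Si](C)(C)C(C)(C)C)CC(=O)O | intermediate
31 | (13S)-8α-hydroxylabdan-15-oic acid | C[C@@H](CC[C@@H]1[C@@]2(C)CCCC(C)(C)[C@@H]2CC[C@@]1(C)O)CC(=O)O | intermediate
32 | (5S,8R,9R,10S,13S)-8α-formyloxylabdan-15-oic acid | C[C@@H](CC[C@@H]1[C@@]2(C)CCCC(C)(C)[C@@H]2CC[C@@]1(C)OC=O)CC(=O)O | target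

Total step count: 21.
Longest linear sequence: 17 steps (1, 2, 3, 4, 6–14, 18–21).

Steps most likely to fail

**1. Step 12.** Both bond-forming sites are crowded: C5 is neopentylic, C10 and C8 become quaternary, and one diene substituent must point inside. Cyclisation may therefore be slower than protodesilylation of the diene, silyl transfer, or arrest after the first C–C bond. Endo and facial control may also erode if warming is needed.

The fallback gives up the cycloaddition and takes the decalin from the chiral pool by known reactions only. It sets out from phosphonium salt 26, which is kept, and replaces triene 18 by purchased (+)-sclareolide F1.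
- Enolate hydroxylation (KN(SiMe3)2, then 2-(phenylsulfonyl)-3-phenyloxaziridine, THF, −78 °C) should give 11-hydroxysclareolide F2 as C11 epimers.
- LiAlH4 reduction gives 13,14,15,16-tetranorlabdane-8α,11,12-triol F3.
- Glycol cleavage with NaIO4 removes C12 and gives 8α-hydroxydriman-11-al F4.
- TBSOTf and 2,6-lutidine give 8α-(tert-butyldimethylsilyloxy)driman-11-al F5.
- Wittig reaction with ylide 27 as in step 18 gives benzyl (11Z,13R)-8α-(tert-butyldimethylsilyloxy)labd-11-en-15-oate F6.
- Hydrogenation of F6 on Pt/C comes back to the route at benzyl ester 29, inside step 19.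

**2. Step 18.** Addition of the bulky β-branched ylide to an aldehyde flanked by two quaternary carbons may be so slow that enolisation, followed by β-elimination of the silanolate, takes over.

The fallback moves the fragment union to C12–C13 and uses only small reagents at C11. It sets out from aldehyde 21.
- Methylenation with Ph3P=CH2 should give 8α-(tert-butyldimethylsilyloxy)-13,14,15,16-tetranorlabda-6,11-diene F7.
- 9-BBN-H adds to the terminal C12, and B-alkyl Suzuki–Miyaura coupling with enol triflate 9 (conditions of step 6) gives ethyl (13E)-8α-(tert-butyldimethylsilyloxy)labda-6,13-dien-15-oate F8.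
- Asymmetric conjugate reduction sets C13 under catalyst control and gives ethyl (13S)-8α-(tert-butyldimethylsilyloxy)labd-6-en-15-oate F9. The copper hydride is generated from CuCl, NaOtBu, p-tol-BINAP and polymethylhydrosiloxane, with the ligand antipode chosen for 13S.
- Hydrogenation on Pt/C gives ethyl (13S)-8α-(tert-butyldimethylsilyloxy)labdan-15-oate F10.
- Saponification with LiOH comes back to the route at acid 30.

**3. Step 13.** The exocyclic carbonyl lies between two quaternary carbons, so thiolate attack may be too slow, or ring opening of the oxazolidinone may become the net outcome.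

The fallback changes from transacylation to hydrolysis followed by a redox adjustment. It sets out from imide 19.
- LiOH with H2O2 (THF–H2O, 0 °C), whose small α-effect nucleophile prefers the exocyclic carbonyl, should give 8α-(tert-butyldimethylsilyloxy)drim-6-en-11-oic acid F11.
- LiAlH4 in refluxing THF gives 8α-(tert-butyldimethylsilyloxy)drim-6-en-11-ol F12.
- Dess–Martin oxidation comes back to the route at aldehyde 21.

Further compounds
F1 | step 12 | (+)-sclareolide (purchased) | O=C1C[C@@H]2[C@@]3(C)CCCC(C)(C)[C@@H]3CC[C@@]2(C)O1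
F2 | step 12 | 11-hydroxysclareolide (C11 epimers) | O=C1C(O)[C@@H]2[C@@]3(C)CCCC(C)(C)[C@@H]3CC[C@@]2(C)O1
F3 | step 12 | 13,14,15,16-tetranorlabdane-8α,11,12-triol (C11 epimers) | OCC(O)[C@@H]1[C@@]2(C)CCCC(C)(C)[C@@H]2CC[C@@]1(C)O
F4 | step 12 | 8α-hydroxydriman-11-al | O=C[C@@H]1[C@@]2(C)CCCC(C)(C)[C@@H]2CC[C@@]1(C)O
F5 | step 12 | 8α-(tert-butyldimethylsilyloxy)driman-11-al | O=C[C@@H]1[C@@]2(C)CCCC(C)(C)[C@@H]2CC[C@@]1(C)O[Si](C)(C)C(C)(C)C
F6 | step 12 | benzyl (11Z,13R)-8α-(tert-butyldimethylsilyloxy)labd-11-en-15-oate | C[C@@H](/C=C\[C@@H]1[C@@]2(C)CCCC(C)(C)[C@@H]2CC[C@@]1(C)O[Si](C)(C)C(C)(C)C)CC(=O)OCc1ccccc1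
F7 | step 18 | 8α-(tert-butyldimethylsilyloxy)-13,14,15,16-tetranorlabda-6,11-diene | C=C[C@@H]1[C@@]2(C)CCCC(C)(C)[C@@H]2C=C[C@@]1(C)O[Si](C)(C)C(C)(C)C
F8 | step 18 | ethyl (13E)-8α-(tert-butyldimethylsilyloxy)labda-6,13-dien-15-oate | CCOC(=O)/C=C(\C)CC[C@@H]1[C@@]2(C)CCCC(C)(C)[C@@H]2C=C[C@@]1(C)O[Si](C)(C)C(C)(C)C
F9 | step 18 | ethyl (13S)-8α-(tert-butyldimethylsilyloxy)labd-6-en-15-oate | C[C@@H](CC[C@@H]1[C@@]2(C)CCCC(C)(C)[C@@H]2C=C[C@@]1(C)O[Si](C)(C)C(C)(C)C)CC(=O)OCC
F10 | step 18 | ethyl (13S)-8α-(tert-butyldimethylsilyloxy)labdan-15-oate | C[C@@H](CC[C@@H]1[C@@]2(C)CCCC(C)(C)[C@@H]2CC[C@@]1(C)O[Si](C)(C)C(C)(C)C)CC(=O)OCC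
F11 | step 13 | 8α-(tert-butyldimethylsilyloxy)drim-6-en-11-oic acid | OC(=O)[C@@H]1[C@@]2(C)CCCC(C)(C)[C@@H]2C=C[C@@]1(C)O[Si](C)(C)C(C)(C)C
F12 | step 13 | 8α-(tert-butyldimethylsilyloxy)drim-6-en-11-ol | OC[C@@H]1[C@@]2(C)CCCC(C)(C)[C@@H]2C=C[C@@]1(C)O[Si](C)(C)C(C)(C)C
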